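**Retrosynthetic overview** (locants follow the dihydronaphthalene numbering of the target: C1 aryl, C2 CH2OH, C3 CHO; ring A = benzo ring with OH at C7 and OMe at C8; ring B = dihydro ring)
1. Vitedoin A 33 ⇐ silyl ether 32 ⇐ epoxy enal 29: ring B is closed last, by the C2–C3 bond, when C3 of the ring A p-hydroxycinnamaldehyde unit opens a terminal epoxide at C2 with inversion.
2. Enabling feature: the C7 hydroxyl of ring A is para to C4a, so its phenoxide is conjugated through C4a–C4=C3 with the formyl group (a vinylogous enolate with C3 as carbon terminus); the CH2OH on C2, 1,2 to the new bond, is the trace of the oxirane.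
3. 29 ⇐ aryl bromide 26 (Suzuki alkenylation at C4a) ⇐ diol 23 ⇐ trans-3-hydroxy-4-aryl-dihydrocoumarin 19, whose lactone is a temporary ring tying the C8 oxygen to the future CH2OH carbon.
4. 19 ⇐ 5-bromo-8-silyloxycoumarin 8 + arylboronic acid 15: rhodium-catalysed asymmetric 1,4-addition sets C1; anti enolate hydroxylation sets the carbinol that becomes C2.
5. Ring order: pyranone (step 1, opened in step 8) → oxirane (step 10) → ring B (step 12).

Key step: step 12

Assumption: the sense of induction in step 6 is assigned by analogy with the known ligand/product correlation for arylboronic acid additions to coumarins; the enantiomeric ligand is used if the 5-bromo substituent reverses it.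

**Step 1**
Reactants: 1 2,3-dihydroxybenzaldehyde; 2 ethyl (triphenylphosphoranylidene)acetate
Product: 4 8-hydroxycoumarin, via hydroxycinnamate ester 3 (not isolated)
Conditions: 2 (1.2 equiv), N,N-diethylaniline, reflux
Reagents that add atoms: ethyl (triphenylphosphoranylidene)acetate, CCOC(=O)C=P(c1ccccc1)(c1ccccc1)c1ccccc1
Why: Wittig olefination of the salicylaldehyde, followed at this temperature by alkene isomerisation and lactonisation of the o-hydroxycinnamate (one-pot coumarin synthesis).

**Step 2**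
Reactants: 4 8-hydroxycoumarin; 5 chlorotriisopropylsilane
Product: 6 8-(triisopropylsilyloxy)coumarin
Conditions: 5 (1.2 equiv), imidazole (2 equiv), DMF, 23 °C
Reagents that add atoms: chlorotriisopropylsilane, CC(C)[Si](Cl)(C(C)C)C(C)C
Why: Imidazole-mediated silylation of the phenol; the bulky group is chosen to shield C7 in step 3 and to resist oxygen-to-oxygen migration later.

**Step 3**
Reactants: 6 8-(triisopropylsilyloxy)coumarin; 7 N-bromosuccinimide
Product: 8 5-bromo-8-(triisopropylsilyloxy)coumarin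
Conditions: 7 (1.05 equiv), MeCN, 0 → 23 °C, dark
Reagents that add atoms: N-bromosuccinimide, O=C1CCC(=O)N1Br
Why: Electrophilic aromatic bromination para to the silyloxy group (C5), the ortho position C7 being shielded by the silyl group and C3 of the pyranone not being activated by an 8-oxygen.

**Step 4**
Reactants: 9 4-bromo-2-methoxyphenol; 5 chlorotriisopropylsilane
Product: 10 (4-bromo-2-methoxyphenoxy)triisopropylsilane
Conditions: 5 (1.2 equiv), imidazole (2 equiv), DMF, 23 °C
Reagents that add atoms: chlorotriisopropylsilane, CC(C)[Si](Cl)(C(C)C)C(C)C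
Why: Standard silylation of the phenol, giving the same protecting group on both phenols.

**Step 5**
Reactants: 10 (4-bromo-2-methoxyphenoxy)triisopropylsilane; 11 triisopropyl borate; 12 water
Product: 15 [3-methoxy-4-(triisopropylsilyloxy)phenyl]boronic acid, via aryllithium 13 (not isolated), via lithium aryltriisopropoxyborate 14 (not isolated)
Conditions: n-BuLi (1.05 equiv), THF, −78 °C; B(OiPr)3, −78 → 23 °C; 1 M HCl
Reagents that add atoms: triisopropyl borate, CC(C)OB(OC(C)C)OC(C)C; water, O
Why: Bromine–lithium exchange, trapping of the aryllithium with the trialkyl borate and hydrolysis of the ate complex (standard boronic acid synthesis).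

**Step 6**
Reactants: 8 5-bromo-8-(triisopropylsilyloxy)coumarin; 15 [3-methoxy-4-(triisopropylsilyloxy)phenyl]boronic acid
Product: 16 (4S)-5-bromo-4-[3-methoxy-4-(triisopropylsilyloxy)phenyl]-8-(triisopropylsilyloxy)chroman-2-one
Conditions: Rh(acac)(C2H4)2 (3 mol%), (S)-SEGPHOS (3.3 mol%), 15 (4 equiv), 1,4-dioxane/H2O 10:1, 60 °C
Reagents that add atoms: [3-methoxy-4-(triisopropylsilyloxy)phenyl]boronic acid, COc1cc(B(O)O)ccc1O[Si](C(C)C)(C(C)C)C(C)C
Why: Hayashi–Miyaura rhodium-catalysed asymmetric 1,4-addition to a coumarin; aryl–rhodium insertion into C3=C4 on the enantioface chosen by the ligand sets the diarylmethine centre (C1 of the target).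

**Step 7**
Reactants: 16 (4S)-lactone; 17 3-phenyl-2-(phenylsulfonyl)oxaziridine
Product: 19 (3R,4S)-5-bromo-3-hydroxy-4-[3-methoxy-4-(triisopropylsilyloxy)phenyl]-8-(triisopropylsilyloxy)chroman-2-one, via sodium enolate 18 (not isolated)
Conditions: NaN(SiMe3)2 (1.2 equiv), THF, −78 °C; 17 (1.5 equiv), −78 °C; AcOH quench
Reagents that add atoms: 3-phenyl-2-(phenylsulfonyl)oxaziridine, O=S(=O)(N1OC1c1ccccc1)c1ccccc1
Why: Enolate hydroxylation with an N-sulfonyloxaziridine; the oxidant approaches the lactone enolate anti to the pseudoaxial C4 aryl group, giving the 3,4-trans carbinol that becomes the oxirane carbon.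

**Step 8**
Reactants: 19 (3R,4S)-hydroxy lactone
Product: 21 (2R,3S)-3-[6-bromo-2-hydroxy-3-(triisopropylsilyloxy)phenyl]-3-[3-methoxy-4-(triisopropylsilyloxy)phenyl]propane-1,2-diol, via lactol 20 (not isolated)
Conditions: LiBH4 (3 equiv), THF, 0 → 23 °C; aqueous work-up
Reagents that add atoms: none
Why: Borohydride reduction of the lactone through the lactol opens the temporary ring to the C8 phenol and the 1,2-diol without touching either stereocentre.

**Step 9**
Reactants: 21 triol; 22 iodomethane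
Product: 23 (2R,3S)-3-[6-bromo-2-methoxy-3-(triisopropylsilyloxy)phenyl]-3-[3-methoxy-4-(triisopropylsilyloxy)phenyl]propane-1,2-diol
Conditions: MeI (1.5 equiv), K2CO3 (1.5 equiv), acetone, 23 °C
Reagents that add atoms: iodomethane, CI
Why: Williamson O-methylation chemoselective for the phenol over the diol; the bulky silyl group on the less hindered neighbouring oxygen is not expected to migrate to the congested C8 oxygen.

**Step 10**
Reactants: 23 diol; 24 4-methylbenzenesulfonyl chloride
Product: 26 (2R)-2-{(S)-[6-bromo-2-methoxy-3-(triisopropylsilyloxy)phenyl][3-methoxy-4-(triisopropylsilyloxy)phenyl]methyl}oxirane, via primary tosylate 25 (not isolated)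
Conditions: TsCl (1.1 equiv), Bu2SnO (5 mol%), Et3N, CH2Cl2, 0 → 23 °C; then K2CO3, MeOH, 0 °C
Reagents that add atoms: none
Why: Tin-catalysed sulfonylation selective for the primary hydroxyl, then intramolecular Williamson closure (3-exo-tet); the C–O bond at the secondary carbinol is never broken, so its configuration is retained.

**Step 11**
Reactants: 26 aryl bromide epoxide; 27 (E)-2-(3,3-diethoxyprop-1-en-1-yl)-4,4,5,5-tetramethyl-1,3,2-dioxaborolane; 12 water
Product: 29 (2E)-3-{3-methoxy-2-[(S)-[3-methoxy-4-(triisopropylsilyloxy)phenyl][(2R)-oxiran-2-yl]methyl]-4-(triisopropylsilyloxy)phenyl}prop-2-enal, via diethyl acetal 28 (not isolated)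
Conditions: Pd(OAc)2 (5 mol%), SPhos (10 mol%), K3PO4, THF/H2O 10:1, 60 °C; then pyridinium p-toluenesulfonate (cat.), acetone/H2O, 23 °C
Reagents that add atoms: (E)-2-(3,3-diethoxyprop-1-en-1-yl)-4,4,5,5-tetramethyl-1,3,2-dioxaborolane, CCOC(OCC)/C=C/B1OC(C)(C)C(C)(C)O1; water, O
Why: Suzuki–Miyaura coupling installs the three-carbon arm at C4a with retention of the (E) geometry, and the aryl-conjugated acetal hydrolyses under acid mild enough to spare the terminal epoxide and the silyl ethers.

**Step 12**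
Reactants: 29 epoxy enal
Product: 32 (1S,2R)-7-hydroxy-2-(hydroxymethyl)-8-methoxy-1-[3-methoxy-4-(triisopropylsilyloxy)phenyl]-1,2-dihydronaphthalene-3-carbaldehyde, via cesium phenoxide 30 (not isolated), via quinone methide alkoxide 31 (not isolated)
Conditions: Cs2CO3 (1.2 equiv), degassed DMF/H2O 20:1, 0.01 M, argon, 23 → 60 °C; AcOH quench
Reagents that add atoms: none
Why: Proposed new method: carbonate should cleave the ring A silyl ether selectively (its phenoxide, para to C4a and conjugated through C4=C3 with the formyl group, is a far better leaving group than the guaiacyl phenoxide of the pendant ring), and the resulting phenoxide 30 is a vinylogous enolate whose carbon terminus C3 opens the oxirane at C2 by SN2 attack to give quinone methide aldehyde 31, which re-aromatises ring A and restores the C3=C4–CHO enal by loss of the C3 proton. The closest known reaction types are the intramolecular opening of epoxides by stabilised enolates (epoxy-nitrile and epoxy-ester cyclisations, malonate–epoxide alkylation), the phosphine-mediated Morita–Baylis–Hillman-type cyclisation of enone epoxides, and the C-protonation of p-hydroxycinnamate phenoxides at this same carbon that underlies their decarboxylation through quinone methides. Ring B is the one ring closed, in a 6-exo-tet (enolexo) mode at the internal oxirane carbon, which the collinear geometry of epoxide opening should favour over 7-endo attack at the CH2 carbon. C2 is set by inversion of the (R)-oxirane carbon and C1 is carried through untouched, so the 1,2-trans (1S,2R) relationship follows from the stereospecific displacement and not from a facial choice. The step needs C- over O-alkylation and intra- over intermolecular reaction: the phenoxide oxygen and the ring carbons ortho to it cannot reach the epoxide, the aldehyde is deactivated as part of the vinylogous carboxylate, and high dilution suppresses intermolecular etherification. The pendant phenol stays silylated so that it cannot engage the epoxide through aryl participation.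

**Step 13**
Reactants: 32 mono-silyl ether
Product: 33 vitedoin A, (1S,2R)-7-hydroxy-1-(4-hydroxy-3-methoxyphenyl)-2-(hydroxymethyl)-8-methoxy-1,2-dihydronaphthalene-3-carbaldehyde
Conditions: Bu4NF (1.2 equiv), AcOH (1.2 equiv), THF, 0 °C
Reagents that add atoms: none
Why: Fluoride cleavage of the remaining aryl silyl ether, buffered with acetic acid so that the phenolic enal is not exposed to base; no stereocentre is affected.

**Compound list**
1 | 2,3-dihydroxybenzaldehyde | O=Cc1cccc(O)c1O | starting material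
2 | ethyl (triphenylphosphoranylidene)acetate | CCOC(=O)C=P(c1ccccc1)(c1ccccc1)c1ccccc1 | starting material
3 | ethyl 3-(2,3-dihydroxyphenyl)prop-2-enoate (E/Z mixture) | CCOC(=O)C=Cc1cccc(O)c1O | intermediate
4 | 8-hydroxycoumarin | O=C1C=Cc2cccc(O)c2O1 | intermediate
5 | chlorotriisopropylsilane | CC(C)[Si](Cl)(C(C)C)C(C)C | starting material
6 | 8-(triisopropylsilyloxy)coumarin | O=C1C=Cc2cccc(O[Si](C(C)C)(C(C)C)C(C)C)c2O1 | intermediate
7 | N-bromosuccinimide | O=C1CCC(=O)N1Br | starting material
8 | 5-bromo-8-(triisopropylsilyloxy)coumarin | O=C1C=Cc2c(Br)ccc(O[Si](C(C)C)(C(C)C)C(C)C)c2O1 | intermediate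
9 | 4-bromo-2-methoxyphenol | COc1cc(Br)ccc1O | starting material
10 | (4-bromo-2-methoxyphenoxy)triisopropylsilane | COc1cc(Br)ccc1O[Si](C(C)C)(C(C)C)C(C)C | intermediate
11 | triisopropyl borate | CC(C)OB(OC(C)C)OC(C)C | starting material
12 | water | O | starting material
13 | [3-methoxy-4-(triisopropylsilyloxy)phenyl]lithium | COc1cc([Li])ccc1O[Si](C(C)C)(C(C)C)C(C)C | intermediate
14 | lithium triisopropoxy[3-methoxy-4-(triisopropylsilyloxy)phenyl]borate | [Li+].COc1cc([B-](OC(C)C)(OC(C)C)OC(C)C)ccc1O[Si](C(C)C)(C(C)C)C(C)C | intermediate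
15 | [3-methoxy-4-(triisopropylsilyloxy)phenyl]boronic acid | COc1cc(B(O)O)ccc1O[Si](C(C)C)(C(C)C)C(C)C | intermediate
16 | (4S)-5-bromo-4-[3-methoxy-4-(triisopropylsilyloxy)phenyl]-8-(triisopropylsilyloxy)chroman-2-one | O=C1C[C@@H](c3ccc(O[Si](C(C)C)(C(C)C)C(C)C)c(OC)c3)c2c(Br)ccc(O[Si](C(C)C)(C(C)C)C(C)C)c2O1 | intermediate
17 | 3-phenyl-2-(phenylsulfonyl)oxaziridine (racemic) | O=S(=O)(N1OC1c1ccccc1)c1ccccc1 | starting material
18 | sodium enolate of 16 | [Na+].[O-]C1=C[C@@H](c3ccc(O[Si](C(C)C)(C(C)C)C(C)C)c(OC)c3)c2c(Br)ccc(O[Si](C(C)C)(C(C)C)C(C)C)c2O1 | intermediate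
19 | (3R,4S)-5-bromo-3-hydroxy-4-[3-methoxy-4-(triisopropylsilyloxy)phenyl]-8-(triisopropylsilyloxy)chroman-2-one (3,4-trans) | O=C1[C@H](O)[C@@H](c3ccc(O[Si](C(C)C)(C(C)C)C(C)C)c(OC)c3)c2c(Br)ccc(O[Si](C(C)C)(C(C)C)C(C)C)c2O1 | intermediate
20 | (3R,4S)-5-bromo-4-[3-methoxy-4-(triisopropylsilyloxy)phenyl]-8-(triisopropylsilyloxy)chromane-2,3-diol (lactol, C2 epimers) | OC1[C@H](O)[C@@H](c3ccc(O[Si](C(C)C)(C(C)C)C(C)C)c(OC)c3)c2c(Br)ccc(O[Si](C(C)C)(C(C)C)C(C)C)c2O1 | intermediate
21 | (2R,3S)-3-[6-bromo-2-hydroxy-3-(triisopropylsilyloxy)phenyl]-3-[3-methoxy-4-(triisopropylsilyloxy)phenyl]propane-1,2-diol | OC[C@H](O)[C@@H](c2ccc(O[Si](C(C)C)(C(C)C)C(C)C)c(OC)c2)c1c(Br)ccc(O[Si](C(C)C)(C(C)C)C(C)C)c1O | intermediate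
22 | iodomethane | CI | starting material
23 | (2R,3S)-3-[6-bromo-2-methoxy-3-(triisopropylsilyloxy)phenyl]-3-[3-methoxy-4-(triisopropylsilyloxy)phenyl]propane-1,2-diol | OC[C@H](O)[C@@H](c2ccc(O[Si](C(C)C)(C(C)C)C(C)C)c(OC)c2)c1c(Br)ccc(O[Si](C(C)C)(C(C)C)C(C)C)c1OC | intermediate
24 | 4-methylbenzenesulfonyl chloride | Cc1ccc(cc1)S(Cl)(=O)=O | starting material
25 | (2R,3S)-3-[6-bromo-2-methoxy-3-(triisopropylsilyloxy)phenyl]-2-hydroxy-3-[3-methoxy-4-(triisopropylsilyloxy)phenyl]propyl 4-methylbenzenesulfonate | Cc1ccc(cc1)S(=O)(=O)OC[C@H](O)[C@@H](c2ccc(O[Si](C(C)C)(C(C)C)C(C)C)c(OC)c2)c1c(Br)ccc(O[Si](C(C)C)(C(C)C)C(C)C)c1OC | intermediate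
26 | (2R)-2-{(S)-[6-bromo-2-methoxy-3-(triisopropylsilyloxy)phenyl][3-methoxy-4-(triisopropylsilyloxy)phenyl]methyl}oxirane | C1O[C@@H]1[C@@H](c2ccc(O[Si](C(C)C)(C(C)C)C(C)C)c(OC)c2)c1c(Br)ccc(O[Si](C(C)C)(C(C)C)C(C)C)c1OC | intermediate
27 | (E)-2-(3,3-diethoxyprop-1-en-1-yl)-4,4,5,5-tetramethyl-1,3,2-dioxaborolane | CCOC(OCC)/C=C/B1OC(C)(C)C(C)(C)O1 | starting material
28 | diethyl acetal of 29 | C1O[C@@H]1[C@@H](c2ccc(O[Si](C(C)C)(C(C)C)C(C)C)c(OC)c2)c1c(/C=C/C(OCC)OCC)ccc(O[Si](C(C)C)(C(C)C)C(C)C)c1OC | intermediate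
29 | (2E)-3-{3-methoxy-2-[(S)-[3-methoxy-4-(triisopropylsilyloxy)phenyl][(2R)-oxiran-2-yl]methyl]-4-(triisopropylsilyloxy)phenyl}prop-2-enal | C1O[C@@H]1[C@@H](c2ccc(O[Si](C(C)C)(C(C)C)C(C)C)c(OC)c2)c1c(/C=C/C=O)ccc(O[Si](C(C)C)(C(C)C)C(C)C)c1OC | intermediate
30 | cesium phenoxide of ring A desilylated 29 | [Cs+].C1O[C@@H]1[C@@H](c2ccc(O[Si](C(C)C)(C(C)C)C(C)C)c(OC)c2)c1c(/C=C/C=O)ccc([O-])c1OC | intermediate
31 | quinone methide aldehyde alkoxide (C3 configuration immaterial) | [Cs+].COc1cc([C@H]2C3=C(OC)C(=O)C=CC3=CC(C=O)[C@@H]2C[O-])ccc1O[Si](C(C)C)(C(C)C)C(C)C | intermediate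
32 | (1S,2R)-7-hydroxy-2-(hydroxymethyl)-8-methoxy-1-[3-methoxy-4-(triisopropylsilyloxy)phenyl]-1,2-dihydronaphthalene-3-carbaldehyde | COc1cc([C@H]2c3c(ccc(O)c3OC)C=C(C=O)[C@@H]2CO)ccc1O[Si](C(C)C)(C(C)C)C(C)C | intermediate
33 | vitedoin A | COc1cc([C@H]2c3c(ccc(O)c3OC)C=C(C=O)[C@@H]2CO)ccc1O | target

**Totals:** 13 steps; longest linear sequence 11 steps (steps 1–3 and 6–13).

**Steps most likely to fail**

1. Step 12 (proposed new method). The phenoxide-conjugated C3 may be too weak a nucleophile, so that the epoxide survives, is consumed by intermolecular etherification, or is attacked at the CH2 carbon (7-endo). The pendant silyl ether may also be lost before ring closure. Fallback with known chemistry, from 29 to 33: bromine is added to the enal at −78 °C to give the 2,3-dibromo aldehyde F1, and Et3N removes HBr to give the (Z)-2-bromo enal F2. Luche reduction (NaBH4, CeCl3·7H2O) gives the bromo allylic alcohol F3. Deprotonation with MeLi, bromine–lithium exchange with t-BuLi at −78 °C and addition of BF3·OEt2 let the vinyllithium open the epoxide 6-exo with inversion (Parham-type anionic cyclisation) to give the ring B diol F4. MnO2 oxidises only the arene-conjugated allylic alcohol to the bis-silyl ether of the target F5, and Bu4NF/AcOH then gives 33.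

2. Step 6. The peri bromine at C5 may slow aryl–rhodium insertion at C4 so that protodeboronation of the electron-rich boronic acid wins, or it may erode facial selectivity. Fallback, from 8 to 23: i-Bu2AlH reduces the coumarin to the (Z)-allylic alcohol phenol F6, and MeI/K2CO3 gives the methyl ether F7. Sharpless asymmetric epoxidation (Ti(OiPr)4, L-(+)-diethyl tartrate, t-BuOOH) gives the cis-(2S,3R)-epoxy alcohol F8. The aryl Grignard reagent F9 (from 10 and Mg) with catalytic copper iodide opens F8 at the benzylic carbon with inversion to give 23. Both stereocentres are then set by reagent control and a stereospecific displacement, bypassing steps 6–9.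

3. Step 3. Bromination may go to C7 or to C3 of the pyranone, or HBr may strip the silyl ether. Fallback, from 4 to 8: the free phenol is brominated first with Bu4NBr3, relying on the para direction of the hydroxyl, to give 5-bromo-8-hydroxycoumarin F10, which is then silylated (chlorotriisopropylsilane, imidazole) to 8.

**Further compounds**
F1 | step 12 | 2,3-dibromo aldehyde from 29 (diastereomer mixture) | C1O[C@@H]1[C@@H](c2ccc(O[Si](C(C)C)(C(C)C)C(C)C)c(OC)c2)c1c(C(Br)C(Br)C=O)ccc(O[Si](C(C)C)(C(C)C)C(C)C)c1OC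
F2 | step 12 | (Z)-2-bromo enal | C1O[C@@H]1[C@@H](c2ccc(O[Si](C(C)C)(C(C)C)C(C)C)c(OC)c2)c1c(/C=C(\Br)C=O)ccc(O[Si](C(C)C)(C(C)C)C(C)C)c1OC
F3 | step 12 | (Z)-2-bromo allylic alcohol | C1O[C@@H]1[C@@H](c2ccc(O[Si](C(C)C)(C(C)C)C(C)C)c(OC)c2)c1c(/C=C(\Br)CO)ccc(O[Si](C(C)C)(C(C)C)C(C)C)c1OC
F4 | step 12 | (1S,2R)-2,3-bis(hydroxymethyl)-1,2-dihydronaphthalene bis-silyl ether | COc1cc([C@H]2c3c(ccc(O[Si](C(C)C)(C(C)C)C(C)C)c3OC)C=C(CO)[C@@H]2CO)ccc1O[Si](C(C)C)(C(C)C)C(C)C
F5 | step 12 | bis(triisopropylsilyl) ether of vitedoin A | COc1cc([C@H]2c3c(ccc(O[Si](C(C)C)(C(C)C)C(C)C)c3OC)C=C(C=O)[C@@H]2CO)ccc1O[Si](C(C)C)(C(C)C)C(C)C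
F6 | step 6 | (Z)-3-[6-bromo-2-hydroxy-3-(triisopropylsilyloxy)phenyl]prop-2-en-1-ol | OC/C=C\c1c(Br)ccc(O[Si](C(C)C)(C(C)C)C(C)C)c1O
F7 | step 6 | (Z)-3-[6-bromo-2-methoxy-3-(triisopropylsilyloxy)phenyl]prop-2-en-1-ol | OC/C=C\c1c(Br)ccc(O[Si](C(C)C)(C(C)C)C(C)C)c1OC
F8 | step 6 | [(2S,3R)-3-[6-bromo-2-methoxy-3-(triisopropylsilyloxy)phenyl]oxiran-2-yl]methanol (cis) | OC[C@@H]1O[C@@H]1c1c(Br)ccc(O[Si](C(C)C)(C(C)C)C(C)C)c1OC
F9 | step 6 | [3-methoxy-4-(triisopropylsilyloxy)phenyl]magnesium bromide | COc1cc([Mg]Br)ccc1O[Si](C(C)C)(C(C)C)C(C)C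
F10 | step 3 | 5-bromo-8-hydroxycoumarin | O=C1C=Cc2c(Br)ccc(O)c2O1
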